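A direct plan would start from ring B, C-acylate the anion of the sulfonyl enaminone A1 with the ring B aroyl chloride A2, and close ring C as the 5-phenylsulfonyl-4-pyranone A3.
It would then build ring A last, by a [4+2] addition of the trioxygenated silyl ketene acetal diene A4 to A3 followed by two eliminations, and would end with hydrogenolysis of the tribenzyl flavonol A5.
Its weakest step would be this ring A annulation: a monocyclic, partly aromatic 4-pyranone has no record as a dienophile, the diene could stop at a Michael adduct or simply lose its silyl group, and the ring closure would be left to chance on the one intermediate that already carries all of ring B.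
The second would be the acylation and cyclisation that make A3: a crowded enaminone anion would have to take a hindered, ortho-substituted aroyl chloride on carbon and not on oxygen, and the resulting diketone would have to close 6-endo without losing the sulfone.
The third would be the run-up as a whole: most of the steps would go into A1, A2 and A4, whose sulfonyl, amino and silyl groups are all thrown away, only to assemble a ring A that can be bought with its four oxygen atoms already in place.

**Plan of the new route**

The retrosynthesis cuts the C2–C1′ bond first, so that ring B leaves as an aryl iodide and the whole A/C half remains as 3,5,7,8-tetramethoxychromone. Ring C is then cut at O1–C2 and C2–C3 (a one-carbon unit) and at C4–C4a (an acylation of 1,2,3,5-tetramethoxybenzene).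
The rings thus arise in the order A (bought), C (closed on ring A in step 2), B (joined last in step 6), the reverse of the direct plan, and the key step forms a bond that the direct plan never makes.
The feature that allows this: C2–H is the only C–H bond of ring C. It sits between the ring oxygen O1 and the oxygen on C3 in a vinylogous ester, so it can be zincated alone and cross-coupled with the ring B iodide.
Ring A needs no cycloaddition and no aromatisation. Which oxygen becomes O1 is settled in step 1 by chelation-controlled cleavage of one methoxy group, and the same chelation to the C4 carbonyl frees the 3- and 5-hydroxyls at the end while the 7-, 8- and 5′-methoxy groups stay.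
No sulfone, enamine anion, diene or acid chloride is needed, and ring C is closed on a small, cheap ketone instead of on late material.
The target has no stereocentre, so only positional selectivity has to be controlled.

Key step: step 6

Remark: 1,2,3,5-tetramethoxybenzene, methoxyacetyl chloride and 3-(benzyloxy)-4-methoxybenzaldehyde are taken as commercial, and TMPZnCl·LiCl (TMP = 2,2,6,6-tetramethylpiperidide) as its commercial solution in THF.

**Route**

Step 1
Reactants: 1 1,2,3,5-tetramethoxybenzene; 2 methoxyacetyl chloride
Product: 4 1-(2-hydroxy-3,4,6-trimethoxyphenyl)-2-methoxyethan-1-one, via tetramethoxyphenyl ketone 3 (not isolated)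
Conditions: 2 (1.2 equiv), AlCl3 (2.5 equiv), Et2O, 0 °C → reflux; then 2 M HCl
Reagents that add atoms: none
Why: Friedel–Crafts acylation at one of the two equivalent free positions of the symmetric arene, followed in the same flask by chelation-controlled cleavage of the methoxy group that lies ortho to the new ketone and is also flanked by a second methoxy group (twisted out of the ring plane and therefore the most basic oxygen), the known course of aluminium chloride acylations of this arene, which places the future O1 next to the future 8-methoxy group.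

Step 2
Reactants: 4 1-(2-hydroxy-3,4,6-trimethoxyphenyl)-2-methoxyethan-1-one
Product: 6 3,5,7,8-tetramethoxy-4H-chromen-4-one, via enaminone 5 (not isolated)
Conditions: Me2NCH(OMe)2 (3 equiv), toluene, 100 °C; evaporate; then 2 M HCl, CH2Cl2, rt
Reagents that add atoms: N,N-dimethylformamide dimethyl acetal, COC(OC)N(C)C
Why: Amide-acetal condensation at the methylene activated by the ketone gives the enaminone, and on acidification the hydrogen-bonded phenol adds to the enamine carbon and expels dimethylamine (6-endo addition–elimination), the standard one-carbon closure of 2-hydroxyaryl ketones to chromones, which here leaves the 3-methoxy group in place and C2 unsubstituted.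

Step 3
Reactants: 7 3-(benzyloxy)-4-methoxybenzaldehyde
Product: 9 3-(benzyloxy)-4-methoxyphenol, via aryl formate 8 (not isolated)
Conditions: mCPBA (1.3 equiv), CH2Cl2, 0 °C → rt; then K2CO3 (cat.), MeOH, rt
Reagents that add atoms: 3-chloroperoxybenzoic acid, O=C(OO)c1cccc(Cl)c1
Why: Baeyer–Villiger (Dakin-type) oxidation in which the electron-rich aryl group, para to a methoxy group, migrates in the Criegee intermediate, followed by methanolysis of the aryl formate.

Step 4
Reactants: 9 3-(benzyloxy)-4-methoxyphenol
Product: 10 2,4-bis(benzyloxy)-1-methoxybenzene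
Conditions: BnBr (1.2 equiv), K2CO3 (1.5 equiv), DMF, 50 °C
Reagents that add atoms: benzyl bromide, BrCc1ccccc1
Why: Williamson ether synthesis on an unhindered phenoxide.

Step 5
Reactants: 10 2,4-bis(benzyloxy)-1-methoxybenzene
Product: 11 1,5-bis(benzyloxy)-2-iodo-4-methoxybenzene
Conditions: NIS (1.05 equiv), CF3CO2H (10 mol %), MeCN, 0 °C → rt, dark
Reagents that add atoms: N-iodosuccinimide, O=C1CCC(=O)N1I
Why: Electrophilic aromatic iodination goes to the one position that is para to one benzyloxy group and ortho to the other, since the site between the two benzyloxy groups is shielded and the site next to the methoxy group is activated by one donor only.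

Step 6
Reactants: 6 3,5,7,8-tetramethoxy-4H-chromen-4-one; 11 1,5-bis(benzyloxy)-2-iodo-4-methoxybenzene
Product: 13 2-[2,4-bis(benzyloxy)-5-methoxyphenyl]-3,5,7,8-tetramethoxy-4H-chromen-4-one, via chromon-2-ylzinc chloride 12 (not isolated)
Conditions: 6 (1.3 equiv), TMPZnCl·LiCl (1.4 equiv), THF, 25 °C; then 11 (1.0 equiv), Pd(OAc)2 (2 mol %), 2-dicyclohexylphosphino-2′,6′-dimethoxybiphenyl (4 mol %), THF, 50 °C
Reagents that add atoms: none
Why: The hindered, non-nucleophilic zinc amide removes the proton at C2 of 6, the only C–H bond of ring C, which is acidified by the adjacent ring oxygen O1 and by its place at the end of the vinylogous ester and can be reached by zinc held at the 3-methoxy oxygen; the resulting covalent C2–Zn bond of 12 neither opens the pyranone nor adds to the C4 carbonyl. Iodide 11 then adds oxidatively to zerovalent palladium, the chromonyl group passes from zinc to palladium and reductive elimination forms the C2–C1′ bond (Negishi coupling), the bulky electron-rich biarylphosphine being chosen to carry the ortho-benzyloxy aryl group through the last two events. The closest known reaction type is the regioselective zincation of chromones and 4-pyranones with TMP-zinc bases followed by palladium-catalysed arylation to flavones. The step closes no ring and creates no stereocentre. The selectivity it needs is positional only: on ring C there is no second C–H bond, the aryl C6–H between two methoxy groups is far less acidic toward this mild base than the vinylic C2–H, and on ring B the site is fixed by the iodine introduced in step 5. In one operation the two halves, each two or three steps from commerce, give the complete carbon skeleton and oxygen pattern of the target.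

Step 7
Reactants: 13 2-[2,4-bis(benzyloxy)-5-methoxyphenyl]-3,5,7,8-tetramethoxy-4H-chromen-4-one
Product: 14 2-(2,4-dihydroxy-5-methoxyphenyl)-3,5,7,8-tetramethoxy-4H-chromen-4-one
Conditions: H2 (1 atm), 10% Pd/C, EtOAc/MeOH, rt
Reagents that add atoms: none
Why: Heterogeneous hydrogenolysis cleaves the two benzyl ethers, while the methyl ethers and the tetrasubstituted C2=C3 bond of the chromone should be inert at ambient pressure.

Step 8
Reactants: 14 2-(2,4-dihydroxy-5-methoxyphenyl)-3,5,7,8-tetramethoxy-4H-chromen-4-one
Product: 15 3,5-dihydroxy-2-(2,4-dihydroxy-5-methoxyphenyl)-7,8-dimethoxy-4H-chromen-4-one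
Conditions: AlBr3 (10 equiv), MeCN, 0 → 40 °C; then 2 M HCl, rt
Reagents that add atoms: none
Why: Chelation-controlled Lewis-acid demethylation, in which aluminium is held by the C4 carbonyl oxygen together with the 5-methoxy oxygen (six-membered chelate) and the 3-methoxy oxygen (five-membered chelate) so that bromide removes only these two methyl groups, the established way from 3,5,7,8-tetramethoxyflavones to 3,5-dihydroxy-7,8-dimethoxyflavones; in acetonitrile the unchelated 7-, 8- and 5′-methoxy groups should stay.

**Compound list**

1 | 1,2,3,5-tetramethoxybenzene | COc1cc(OC)c(OC)c(OC)c1 | starting material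
2 | methoxyacetyl chloride | COCC(=O)Cl | starting material
3 | 2-methoxy-1-(2,3,4,6-tetramethoxyphenyl)ethan-1-one (not isolated) | COCC(=O)c1c(OC)cc(OC)c(OC)c1OC | intermediate
4 | 1-(2-hydroxy-3,4,6-trimethoxyphenyl)-2-methoxyethan-1-one | COCC(=O)c1c(OC)cc(OC)c(OC)c1O | intermediate
5 | 3-(dimethylamino)-1-(2-hydroxy-3,4,6-trimethoxyphenyl)-2-methoxyprop-2-en-1-one (alkene geometry not controlled; not isolated) | CN(C)C=C(OC)C(=O)c1c(OC)cc(OC)c(OC)c1O | intermediate
6 | 3,5,7,8-tetramethoxy-4H-chromen-4-one | COc1coc2c(OC)c(OC)cc(OC)c2c1=O | intermediate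
7 | 3-(benzyloxy)-4-methoxybenzaldehyde | COc1ccc(C=O)cc1OCc1ccccc1 | starting material
8 | 3-(benzyloxy)-4-methoxyphenyl formate (not isolated) | COc1ccc(OC=O)cc1OCc1ccccc1 | intermediate
9 | 3-(benzyloxy)-4-methoxyphenol | COc1ccc(O)cc1OCc1ccccc1 | intermediate
10 | 2,4-bis(benzyloxy)-1-methoxybenzene | COc1ccc(OCc2ccccc2)cc1OCc1ccccc1 | intermediate
11 | 1,5-bis(benzyloxy)-2-iodo-4-methoxybenzene | COc1cc(I)c(OCc2ccccc2)cc1OCc1ccccc1 | intermediate
12 | (3,5,7,8-tetramethoxy-4-oxo-4H-chromen-2-yl)zinc chloride (as its LiCl complex; not isolated) | COc1c([Zn]Cl)oc2c(OC)c(OC)cc(OC)c2c1=O | intermediate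
13 | 2-[2,4-bis(benzyloxy)-5-methoxyphenyl]-3,5,7,8-tetramethoxy-4H-chromen-4-one | COc1cc(-c2oc3c(OC)c(OC)cc(OC)c3c(=O)c2OC)c(OCc2ccccc2)cc1OCc1ccccc1 | intermediate
14 | 2-(2,4-dihydroxy-5-methoxyphenyl)-3,5,7,8-tetramethoxy-4H-chromen-4-one | COc1cc(-c2oc3c(OC)c(OC)cc(OC)c3c(=O)c2OC)c(O)cc1O | intermediate
15 | 3,5-dihydroxy-2-(2,4-dihydroxy-5-methoxyphenyl)-7,8-dimethoxy-4H-chromen-4-one | COc1cc(-c2oc3c(OC)c(OC)cc(O)c3c(=O)c2O)c(O)cc1O | target

**Count and risks**

Total step count: 8. Longest linear sequence: 6 steps (steps 3, 4, 5, 6, 7, 8, from 7); the ring A/C branch is 5 steps (steps 1, 2, 6, 7, 8).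

Steps most likely to fail:

Step 6. The zincation may be incomplete or unselective (competing deprotonation at C6 of ring A, or attack at C2 with opening of the pyranone), or transmetalation between the two hindered partners may stall so that protodezincation and homocoupling take over. Ring C would then be closed around ring B by a Baker–Venkataraman sequence, setting out from 4 and 11 and returning to the route at 13. Iodine–magnesium exchange on 11 (iPrMgCl·LiCl, THF, −20 °C) would give [2,4-bis(benzyloxy)-5-methoxyphenyl]magnesium chloride F1, and carboxylation (CO2, then dilute HCl) would give 2,4-bis(benzyloxy)-5-methoxybenzoic acid F2. Oxalyl chloride with catalytic DMF would give 2,4-bis(benzyloxy)-5-methoxybenzoyl chloride F3. O-Acylation of 4 (pyridine, catalytic 4-dimethylaminopyridine) would give 3,5,6-trimethoxy-2-(2-methoxyacetyl)phenyl 2,4-bis(benzyloxy)-5-methoxybenzoate F4. KOH in pyridine at 50 °C would move the aroyl group from oxygen to the methoxy-bearing carbon to give 1-[2,4-bis(benzyloxy)-5-methoxyphenyl]-3-(2-hydroxy-3,4,6-trimethoxyphenyl)-2-methoxypropane-1,3-dione F5, and AcOH with catalytic H2SO4 would close it with loss of water to 13.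

Step 8. The 3-methoxy group may resist cleavage, or selectivity may be lost on the assembled flavonol (attack on the 8- or 5′-methoxy group, or acid-induced opening and reclosure of ring C toward the 5,6,7-oxygenated isomer). The demethylation would then be moved to the cheap chromone, where forcing conditions cost nothing, setting out from 6 and returning to the route at 15. AlBr3 in MeCN would give 3,5-dihydroxy-7,8-dimethoxy-4H-chromen-4-one F6, and BnBr with K2CO3 in DMF at 80 °C would give 3,5-bis(benzyloxy)-7,8-dimethoxy-4H-chromen-4-one F7. Zincation as in step 6 would give [3,5-bis(benzyloxy)-7,8-dimethoxy-4-oxo-4H-chromen-2-yl]zinc chloride F8, and coupling with 11 would give 3,5-bis(benzyloxy)-2-[2,4-bis(benzyloxy)-5-methoxyphenyl]-7,8-dimethoxy-4H-chromen-4-one F9. Hydrogenolysis (H2, 10% Pd/C) of its four benzyl ethers would give 15 with no late demethylation at all.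

Step 1. Acylation and ether cleavage share one Lewis acid, so over-demethylation (both ortho methoxy groups, or the side-chain methyl ether) or incomplete acylation may result. The two events would then be separated and the bond made with the arene as the nucleophile, setting out from 1 and returning to the route at 4. Lithiation of 1 between two methoxy groups (n-BuLi, N,N,N′,N′-tetramethylethylenediamine, THF, 0 °C) would give (2,3,4,6-tetramethoxyphenyl)lithium F10. Acylation with N,2-dimethoxy-N-methylacetamide would give ketone 3, now isolated. One equivalent of BCl3 (CH2Cl2, −78 → −10 °C) would then cleave only the chelated, doubly flanked 2-methoxy group to give 4.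

**Further compounds**

F1 | step 6 | [2,4-bis(benzyloxy)-5-methoxyphenyl]magnesium chloride | COc1cc([Mg]Cl)c(OCc2ccccc2)cc1OCc1ccccc1
F2 | step 6 | 2,4-bis(benzyloxy)-5-methoxybenzoic acid | COc1cc(C(=O)O)c(OCc2ccccc2)cc1OCc1ccccc1
F3 | step 6 | 2,4-bis(benzyloxy)-5-methoxybenzoyl chloride | COc1cc(C(=O)Cl)c(OCc2ccccc2)cc1OCc1ccccc1
F4 | step 6 | 3,5,6-trimethoxy-2-(2-methoxyacetyl)phenyl 2,4-bis(benzyloxy)-5-methoxybenzoate | COCC(=O)c1c(OC)cc(OC)c(OC)c1OC(=O)c1cc(OC)c(OCc2ccccc2)cc1OCc1ccccc1
F5 | step 6 | 1-[2,4-bis(benzyloxy)-5-methoxyphenyl]-3-(2-hydroxy-3,4,6-trimethoxyphenyl)-2-methoxypropane-1,3-dione (racemic, enolisable) | COC(C(=O)c1c(OC)cc(OC)c(OC)c1O)C(=O)c1cc(OC)c(OCc2ccccc2)cc1OCc1ccccc1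
F6 | step 8 | 3,5-dihydroxy-7,8-dimethoxy-4H-chromen-4-one | COc1cc(O)c2c(=O)c(O)coc2c1OC
F7 | step 8 | 3,5-bis(benzyloxy)-7,8-dimethoxy-4H-chromen-4-one | COc1cc(OCc2ccccc2)c2c(=O)c(OCc3ccccc3)coc2c1OC
F8 | step 8 | [3,5-bis(benzyloxy)-7,8-dimethoxy-4-oxo-4H-chromen-2-yl]zinc chloride | COc1cc(OCc2ccccc2)c2c(=O)c(OCc3ccccc3)c([Zn]Cl)oc2c1OC
F9 | step 8 | 3,5-bis(benzyloxy)-2-[2,4-bis(benzyloxy)-5-methoxyphenyl]-7,8-dimethoxy-4H-chromen-4-one | COc1cc(-c2oc3c(OC)c(OC)cc(OCc4ccccc4)c3c(=O)c2OCc2ccccc2)c(OCc2ccccc2)cc1OCc1ccccc1
F10 | step 1 | (2,3,4,6-tetramethoxyphenyl)lithium | [Li]c1c(OC)cc(OC)c(OC)c1OC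
A1 | direct plan | 1-(benzyloxy)-4-(dimethylamino)-3-(phenylsulfonyl)but-3-en-2-one | CN(C)C=C(C(=O)COCc1ccccc1)S(=O)(=O)c1ccccc1
A2 | direct plan | 2,4-bis(benzyloxy)-5-methoxybenzoyl chloride | COc1cc(C(=O)Cl)c(OCc2ccccc2)cc1OCc1ccccc1
A3 | direct plan | 3-(benzyloxy)-2-[2,4-bis(benzyloxy)-5-methoxyphenyl]-5-(phenylsulfonyl)-4H-pyran-4-one | COc1cc(-c2occ(S(=O)(=O)c3ccccc3)c(=O)c2OCc2ccccc2)c(OCc2ccccc2)cc1OCc1ccccc1
A4 | direct plan | (1Z,3Z)-1,3,4-trimethoxy-1-(trimethylsilyloxy)buta-1,3-diene | CO/C=C(OC)/C=C(/OC)O[Si](C)(C)C
A5 | direct plan | 3-(benzyloxy)-2-[2,4-bis(benzyloxy)-5-methoxyphenyl]-5-hydroxy-7,8-dimethoxy-4H-chromen-4-one | COc1cc(-c2oc3c(OC)c(OC)cc(O)c3c(=O)c2OCc2ccccc2)c(OCc2ccccc2)cc1OCc1ccccc1
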